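Assumption: poly-L-leucine is treated as a purchasable catalyst (it is also made in one operation from L-leucine N-carboxyanhydride), and a sequence run in one flask without isolation is counted as one step.

**Retrosynthetic overview**
1. Target 10 ⇒ 2'-hydroxychalcone 7: open ring C at O1–C2 and remove the C3 hydroxyl. Forward, the chalcone's own 2'-oxygen closes ring C while C3 is oxygenated in the same flask, the chalcone → flavanonol order of flavonoid biosynthesis compressed into one enantioselective operation that sets C2 and C3.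
2. 7 ⇒ triol chalcone 6 (silyl groups on the 4- and 4'-oxygens only) ⇒ Claisen–Schmidt union of ring A ketone 3 and ring B aldehyde 5.
3. 3 and 5 ⇒ direct aromatic C-prenylation of 2,4-dihydroxyacetophenone 1 and 4-hydroxybenzaldehyde 4 with prenyl bromide 2.
4. Ring order: rings A and B are bought; ring C is the only ring made and is formed last.

**Route**

Step 1
Reactants: 1 2,4-dihydroxyacetophenone; 2 prenyl bromide (1-bromo-3-methylbut-2-ene)
Product: 3 1-[2,4-dihydroxy-3-(3-methylbut-2-en-1-yl)phenyl]ethan-1-one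
Conditions: KOH (10% aq, 2 equiv), 2 (1.0 equiv), 0 °C → rt, 24 h; dil. HCl; chromatography (removes 5-prenyl, O-prenyl and diprenyl by-products)
Reagents that add atoms: none
Why: Phenoxide C-alkylation (SN2) in water, where hydrogen bonding to the oxygens steers the allylic bromide to carbon and C3, flanked by both oxygens of the resorcinolate, is the most nucleophilic ring position; no stereocentre is formed.

Step 2
Reactants: 4 4-hydroxybenzaldehyde; 2 prenyl bromide
Product: 5 4-hydroxy-3-(3-methylbut-2-en-1-yl)benzaldehyde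
Conditions: KOH (10% aq, 1.5 equiv), 2 (1.0 equiv), rt, 48 h; dil. HCl; chromatography (removes the O-prenyl ether)
Reagents that add atoms: none
Why: Ortho C-alkylation of the phenoxide in water (SN2), the para position being blocked and the two ortho positions equivalent, so only one C-prenyl isomer can form; no stereocentre is formed.

Step 3
Reactants: 3 1-[2,4-dihydroxy-3-(3-methylbut-2-en-1-yl)phenyl]ethan-1-one; 5 4-hydroxy-3-(3-methylbut-2-en-1-yl)benzaldehyde
Product: 6 (E)-1-[2,4-dihydroxy-3-(3-methylbut-2-en-1-yl)phenyl]-3-[4-hydroxy-3-(3-methylbut-2-en-1-yl)phenyl]prop-2-en-1-one (2',4,4'-trihydroxy-3,3'-diprenylchalcone)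
Conditions: KOH (60% aq)/EtOH, degassed, 0 °C → rt, 48–72 h; then cold 1 M HCl to pH 5
Reagents that add atoms: none
Why: Claisen–Schmidt condensation, in which the methyl ketone enolate adds to the non-enolisable aldehyde and E1cB dehydration gives the (E)-enone; concentrated KOH compensates for the phenoxide-deactivated partners, and the prenyl groups are inert to base.

Step 4
Reactants: 6 2',4,4'-trihydroxy-3,3'-diprenylchalcone
Product: 7 (E)-1-[2-hydroxy-3-(3-methylbut-2-en-1-yl)-4-(triisopropylsilyloxy)phenyl]-3-[3-(3-methylbut-2-en-1-yl)-4-(triisopropylsilyloxy)phenyl]prop-2-en-1-one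
Conditions: TIPSCl (2.3 equiv), imidazole (5 equiv), DMF, 0 °C → rt
Reagents that add atoms: triisopropylsilyl chloride (TIPSCl), CC(C)[Si](Cl)(C(C)C)C(C)C
Why: Chemoselective O-silylation of the two free phenols, the 2'-OH being hydrogen-bonded to the ketone and flanked by a prenyl group and therefore unreactive; masking the 4- and 4'-oxygens prevents the phenoxides that would switch off the enone in step 5.

Step 5
Reactants: 7 bis-TIPS 2'-hydroxychalcone
Product: 10 (2R,3R)-3-hydroxyglabrol, via epoxychalcone 8 (not isolated), via bis-TIPS flavanonol 9 (not isolated)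
Conditions: poly-L-leucine (silica-supported), urea–H2O2 (1.3 equiv), DBU (2.5 equiv), THF, 0 °C → rt, stop when 7 is consumed; filter; then AcOH (6 equiv), TBAF (2.5 equiv), 0 °C, same flask; aq. Na2S2O3 work-up
Reagents that add atoms: urea–hydrogen peroxide, NC(N)=O.OO
Why: Proposed new method: a Juliá–Colonna epoxidation run on the free 2'-hydroxychalcone so that ring closure follows in the same flask (an enantioselective Algar–Flynn–Oyamada reaction), in which hydroperoxide bound at the N-terminus of the poly-L-leucine helix gives the (αR,βS)-epoxide 8 and so fixes C3 as R, and the neighbouring 2'-phenoxide (or the phenol after the AcOH quench) opens the epoxide 6-endo at the benzylic carbon, activated by the para-silyloxyaryl group and favoured over 5-exo attack in the absence of a 6'-substituent, with inversion to set C2 as R (2,3-trans); the closest known chemistry is poly-amino-acid epoxidation of 2'-O-protected chalcones followed by deprotection–cyclisation to trans-dihydroflavonols, and buffered fluoride then cleaves both aryl TIPS ethers without touching C2, C3 or the prenyl groups (no nitrile solvent, so no peroxyimidic acid forms to epoxidise them).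

**Compound list**
1 | 2,4-dihydroxyacetophenone | CC(=O)c1ccc(O)cc1O | starting material
2 | prenyl bromide (1-bromo-3-methylbut-2-ene) | CC(C)=CCBr | starting material
3 | 1-[2,4-dihydroxy-3-(3-methylbut-2-en-1-yl)phenyl]ethan-1-one | CC(=O)c1ccc(O)c(CC=C(C)C)c1O | intermediate
4 | 4-hydroxybenzaldehyde | O=Cc1ccc(O)cc1 | starting material
5 | 4-hydroxy-3-(3-methylbut-2-en-1-yl)benzaldehyde | CC(C)=CCc1cc(C=O)ccc1O | intermediate
6 | (E)-2',4,4'-trihydroxy-3,3'-diprenylchalcone | CC(C)=CCc1cc(/C=C/C(=O)c2ccc(O)c(CC=C(C)C)c2O)ccc1O | intermediate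
7 | (E)-2'-hydroxy-3,3'-diprenyl-4,4'-bis(triisopropylsilyloxy)chalcone | CC(C)=CCc1cc(/C=C/C(=O)c2ccc(O[Si](C(C)C)(C(C)C)C(C)C)c(CC=C(C)C)c2O)ccc1O[Si](C(C)C)(C(C)C)C(C)C | intermediate
8 | [2-hydroxy-3-prenyl-4-(triisopropylsilyloxy)phenyl][(2R,3S)-3-[3-prenyl-4-(triisopropylsilyloxy)phenyl]oxiran-2-yl]methanone (trans epoxide, αR,βS; formed in the flask in step 5) | CC(C)=CCc1c(O)c(ccc1O[Si](C(C)C)(C(C)C)C(C)C)C(=O)[C@@H]1O[C@H]1c1ccc(O[Si](C(C)C)(C(C)C)C(C)C)c(CC=C(C)C)c1 | intermediate
9 | (2R,3R)-3-hydroxy-8-prenyl-2-[3-prenyl-4-(triisopropylsilyloxy)phenyl]-7-(triisopropylsilyloxy)chroman-4-one (2,3-trans; formed in the flask in step 5) | CC(C)=CCc1cc([C@H]2Oc3c(ccc(O[Si](C(C)C)(C(C)C)C(C)C)c3CC=C(C)C)C(=O)[C@@H]2O)ccc1O[Si](C(C)C)(C(C)C)C(C)C | intermediate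
10 | 3-hydroxyglabrol, (2R,3R)-3,7-dihydroxy-2-[4-hydroxy-3-(3-methylbut-2-en-1-yl)phenyl]-8-(3-methylbut-2-en-1-yl)chroman-4-one | CC(C)=CCc1cc([C@H]2Oc3c(ccc(O)c3CC=C(C)C)C(=O)[C@@H]2O)ccc1O | target

**Step count**
Total: 5 steps. Longest linear sequence: 4 steps (1 → 3 → 6 → 7 → 10, or 4 → 5 → 6 → 7 → 10).

**Steps most likely to fail, each with a fallback**

Step 5 (highest risk). The 2'-phenoxide lowers the electrophilicity of the enone and may not fit the peptide binding site, so rate or ee can suffer. In base the product can be oxidised on to the flavonol or ring-opened, the epoxide can close 5-exo to aurone-type products, and DBU/hydroperoxide may strip a TIPS group early. The fallback separates oxidation from ring closure; it sets out from 7 and comes back at 9. Cap the 2'-OH of 7 (MOMCl, NaH, DMF, 0 °C) to give the 2'-O-methoxymethyl chalcone F1. Epoxidise it under the same poly-L-leucine/urea–H2O2/DBU conditions, which have direct precedent for 2'-O-protected chalcones, to the (αR,βS)-epoxide F2. Treat F2 with HCl in MeOH–THF at 40 °C; this removes the MOM group, and the freed phenol opens the epoxide at the benzylic carbon to give 9. Compound 9 is desilylated with TBAF/AcOH as in step 5.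

Step 3. The triply deprotonated partners condense slowly and the yield may be poor. The fallback sets out from 3 and 5 and comes back at 6. Mask the 4-hydroxyl of each (MOMCl, K2CO3, acetone; the chelated 2-OH of 3 stays free) to give 1-[2-hydroxy-4-(methoxymethoxy)-3-prenylphenyl]ethan-1-one F3 and 4-(methoxymethoxy)-3-prenylbenzaldehyde F4. These condense readily (KOH, EtOH, rt) to 2'-hydroxy-4,4'-bis(methoxymethoxy)-3,3'-diprenylchalcone F5. HCl (3 M) in MeOH at 40 °C then gives 6.

Step 1. Direct C-prenylation gives the 3-prenyl ketone only in modest yield beside the 5-prenyl, O-prenyl and diprenyl products. The fallback sets out from 1 and comes back at 3. Alkylate the 4-OH of 1 (3-chloro-3-methylbut-1-yne, K2CO3, KI, CuI cat., acetone, reflux) to give 1-[2-hydroxy-4-(2-methylbut-3-yn-2-yloxy)phenyl]ethan-1-one F6. Semi-hydrogenate it (H2, Pd/CaCO3 poisoned with Pb(OAc)2, quinoline, EtOAc) to the 1,1-dimethylallyl ether 1-[2-hydroxy-4-(2-methylbut-3-en-2-yloxy)phenyl]ethan-1-one F7. Heat F7 in N,N-diethylaniline at 180 °C; the aromatic Claisen rearrangement delivers the prenyl group to C3, the position between the two oxygens, and gives 3.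

**Further compounds**
F1 | step 5 | (E)-2'-(methoxymethoxy)-3,3'-diprenyl-4,4'-bis(triisopropylsilyloxy)chalcone | CC(C)=CCc1cc(/C=C/C(=O)c2ccc(O[Si](C(C)C)(C(C)C)C(C)C)c(CC=C(C)C)c2OCOC)ccc1O[Si](C(C)C)(C(C)C)C(C)C
F2 | step 5 | [2-(methoxymethoxy)-3-prenyl-4-(triisopropylsilyloxy)phenyl][(2R,3S)-3-[3-prenyl-4-(triisopropylsilyloxy)phenyl]oxiran-2-yl]methanone | CC(C)=CCc1c(OCOC)c(ccc1O[Si](C(C)C)(C(C)C)C(C)C)C(=O)[C@@H]1O[C@H]1c1ccc(O[Si](C(C)C)(C(C)C)C(C)C)c(CC=C(C)C)c1
F3 | step 3 | 1-[2-hydroxy-4-(methoxymethoxy)-3-(3-methylbut-2-en-1-yl)phenyl]ethan-1-one | CC(=O)c1ccc(OCOC)c(CC=C(C)C)c1O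
F4 | step 3 | 4-(methoxymethoxy)-3-(3-methylbut-2-en-1-yl)benzaldehyde | CC(C)=CCc1cc(C=O)ccc1OCOC
F5 | step 3 | (E)-2'-hydroxy-4,4'-bis(methoxymethoxy)-3,3'-diprenylchalcone | CC(C)=CCc1cc(/C=C/C(=O)c2ccc(OCOC)c(CC=C(C)C)c2O)ccc1OCOC
F6 | step 1 | 1-[2-hydroxy-4-(2-methylbut-3-yn-2-yloxy)phenyl]ethan-1-one | CC(=O)c1ccc(OC(C)(C)C#C)cc1O
F7 | step 1 | 1-[2-hydroxy-4-(2-methylbut-3-en-2-yloxy)phenyl]ethan-1-one | CC(=O)c1ccc(OC(C)(C)C=C)cc1O
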